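Picture the free enzyme and the homo dimer as two takers of one starting material, A, while the second substrate, B, feeds the enzyme's round.

| flask | starting material | second substrate | free enzyme | remark | time |
|---|---|---|---|---|---|
| north-east | 0.10 M | 0.13 M | 1.7 µM | run made earlier |  |
| east | 0.067 M | 0.13 M | 1.7 µM | run made earlier |  |
| south-east | 0.15 M | 0.13 M | 1.7 µM | run made earlier |  |
| north-west | 0.10 M | 0.13 M | 3.4 µM | run made earlier |  |
| dusk | 0.10 M | 0.130 M | 1.7 µM | everything together at the start | 20 h |
| midnight | 0.10 M | 0.130 M (fed, over 8.0 h) | 1.7 µM | all else is in the flask from the start; the feed brings no volume worth counting | 20 h |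
| spring | 0.10 M (fed, over 8.0 h) | 0.130 M | 1.7 µM | all else is in the flask from the start; the feed brings no volume worth counting | 20 h |
| noon | 0.10 M (fed, over 50 min) | 0.130 M | 1.7 µM | all else is in the flask from the start; the feed brings no volume worth counting | 20 h |

| run | time / h | target / % |
|---|---|---|
| north-east | 1.00 | 4.9 |
| north-east | 3.00 | 12.8 |
| north-east | 6.00 | 24.6 |
| north-east | 8.00 | 31.3 |
| north-east | 12.0 | 39.6 |
| north-east | 15.0 | 38.5 |
| north-east | 20.0 | 38.6 |
| east | 0.833 | 5.7 |
| east | 2.50 | 15.7 |
| east | 5.00 | 30.6 |
| east | 6.00 | 35.7 |
| east | 10.0 | 51.9 |
| east | 12.0 | 52.7 |
| east | 15.0 | 52.5 |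
| south-east | 0.833 | 3.5 |
| south-east | 2.50 | 7.5 |
| south-east | 5.00 | 13.9 |
| south-east | 6.00 | 17.6 |
| south-east | 10.0 | 25.2 |
| south-east | 12.0 | 27.6 |
| south-east | 15.0 | 27.8 |
| north-west | 1.33 | 11.7 |
| north-west | 4.00 | 30.6 |
| north-west | 8.00 | 49.2 |
| north-west | 12.0 | 48.9 |
| north-west | 15.0 | 49.5 |

(each reading ± 0.5 percentage points)

- percent here means starting material units held: one homo dimer or resting dimer counts as two
- the numbers in the tables scatter by 0.5 percentage points (one standard deviation)
- candidate steps: second substrate + loaded enzyme <-> second complex; starting material + free enzyme <-> first complex; 2 second complex <-> resting dimer; second complex -> free enzyme + target; first complex -> loaded enzyme + first product; 2 starting material -> homo dimer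

- which flask leads in amount of target, in percent of the starting material charged ("all alike" within 1.5 percentage points) (dusk / midnight / spring / noon / all alike)
- how much target is there at the end, in percent of the starting material charged: dusk
- how much target is there at the end, in percent of the starting material charged: midnight
- how much target is there at the end, in percent of the starting material charged: spring
- how much target is there at the end, in percent of the starting material charged: noon

Let the enzyme take A at a steady rate V, as the early readings suggest, and let dimerisation go with A squared. Each A lost then reaches target with a share of one over one plus (A/s) squared. Far above s, that share goes as (s/A) squared, so the extra target between two charges is s squared times the difference of their reciprocals. Apply this to the east and south-east plateaus: 52.5 % of 0.067 M and 27.8 % of 0.15 M. This gives s = 0.0281 M, the balance level: the A at which both takers get half, the zero of the scale.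

Percent target then follows charge over s, and s goes as the root of V. Test this on north-west: double enzyme acts like a charge of 0.0707 M, and its plateau of 49.5 % stands near east's 52.5 %.

Now bracket midnight. If the rate ignores B, midnight repeats north-east, so the upper bound is 38.6 %. If the rate follows B, fed B averages at most half its charge, which acts like a charge of at least 0.141 M, so take south-east's 27.8 % as a rough lower mark, not a proven floor. Tighten it: in north-east the rate fell to a reading of 0.867 of its early value while mean B fell to 0.873 of its own. So take the rate as following B: interpolating between the south-east and north-east plateaus at that least charge gives an estimate of 29.7 %.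

The forecast gives 38.6 %, 37.5 %, 60 % and 40.3 % for dusk, midnight, spring and noon, with spring leading. Its midnight lies inside the bracket but above my figure, for it holds that “the rate barely depends on B”.

The flasks give dusk 39.3 %, midnight 29.6 %, spring 57.9 % and noon 41.2 %, with spring leading. Over the first 8.0 h, mean B stood at 0.0581 M in midnight against 0.113 M in dusk, about half. Scaled by the root of that ratio, midnight's balance level is 0.0201 M, and mean A over those hours, 0.0390 M, stood above it.

    second substrate + loaded enzyme ⇌ second complex (K = 2.60 L mol⁻¹, k = 3.20 × 10⁵ L mol⁻¹ min⁻¹)
    starting material + free enzyme ⇌ first complex (K = 79.0 L mol⁻¹, k = 1.10 × 10⁵ L mol⁻¹ min⁻¹)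
    2 second complex ⇌ resting dimer, settled at all times (K = 3.80 × 10⁵ L mol⁻¹)
    second complex → free enzyme + target (k = 210 min⁻¹)
    first complex → loaded enzyme + first product (k = 450 min⁻¹)
    2 starting material → homo dimer (k = 0.0360 L mol⁻¹ min⁻¹)

Take the neighbour of midnight charged with 0.025 M of A. Its charge lies near that balance level, so average the share at the two ends, one at the finish and the charge's share at the start: this gives 69.6 %. The computed flask gives 70.0 %.

(The data are simulated from invented constants, and the scatter is random.)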